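Readings and results were computed for an exercise; scatter was added.

**Start here.** Take the four flasks and the three earlier runs, and set the clock of the feed against the clock of the solid.

| setting | oak | ash | birch | north-east | east | west | south-east |
|---|---|---|---|---|---|---|---|
| solid substrate | 1 M | 2.2 M | 1.5 M | 1.5 M | 1.5 M | 1.5 M | 1.5 M |
| partner | 1.58 M (fed, over 1.5 min) | 1.58 M (fed, over 1.5 min) | 0.79 M (fed, over 1.5 min) | 1.58 M (fed, over 1.5 min) | 1.58 M (fed, over 0.40 min) | 1.58 M (fed, over 1.5 min) | 1.58 M (fed, over 0.40 min) |
| temperature | 42 °C | 59 °C | 42 °C | 65 °C | 65 °C | 35 °C | 35 °C |
| remark | run made earlier; the fed solution adds 1.0 times the starting volume | run made earlier; the fed solution adds 1.0 times the starting volume | run made earlier; the fed solution adds 1.0 times the starting volume | the fed solution adds 1.0 times the starting volume | the fed solution adds 1.0 times the starting volume | the fed solution adds 1.0 times the starting volume | the fed solution adds 1.0 times the starting volume |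
| time |  |  |  | 2.5 min | 2.5 min | 2.5 min | 2.5 min |

oak run (percent of the solid substrate charged)

| time / min | target / % | solid substrate / % |
|---|---|---|
| 0.200 | 2.1 | 55.1 |
| 0.417 | 8.6 | 29.0 |
| 0.667 | 19.9 | 4.4 |
| 1.33 | 47.5 | 0 |
| 2.50 | 63.1 | 0 |

ash run (percent of the solid substrate charged)

| time / s | target / % | solid substrate / % |
|---|---|---|
| 10.0 | 1.1 | 81.6 |
| 12.0 | 1.6 | 79.1 |
| 25.0 | 7.6 | 65.6 |
| 40.0 | 13.8 | 49.0 |
| 50.0 | 18.5 | 36.9 |

birch run (percent of the solid substrate charged)

| time / min | target / % | solid substrate / % |
|---|---|---|
| 0.500 | 3.9 | 49.3 |
| 1.00 | 13.2 | 22.3 |
| 1.50 | 22.1 | 0.2 |
| 2.00 | 26.5 | 0 |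
| 2.50 | 26.2 | 0 |

(readings scatter by 0.3 percentage points)

- charges are per starting volume, the dose included; the dosed solution carries all of it
- as a solid, counted per litre of solution: solid substrate
- at the start none of the solid substrate is in solution
- what has only dissolved of solid substrate counts as not reacted

* all flasks from highest to lowest amount of target, in percent of the solid substrate charged, at 2.5 min (north-east / east / west / south-east)
* the same order at 30 s (north-east / east / west / south-east)
* the amount of target, in percent of the solid substrate charged of the flask you put first, at 2.5 min
* the amount of target, in percent of the solid substrate charged of the flask you put last, at 2.5 min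

**First rung.** The solid leaves first: at 0.667 min the oak run holds 4.4% of its solid but only 19.9% target, so far more substrate has left the solid than has become target, and we take the gap to be mostly substrate in solution, waiting for partner.

**Second rung.** The feed runs at a steady rate (a semi-batch dose), so integrating it gives partner fed, per starting volume, as 1.58 M times the elapsed time over the dosing time. That amount equals the solid charged at the equivalence time 1.42 min for the slow dose, and at 0.380 min for the quick one. As a yardstick, birch, at 42 °C with the same solid charge, is down to 0.2% of solid at 1.50 min. The slow dose's equivalence time lies close to that reading, and the quick dose's lies well before it.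

**Third rung.** Target comes last, and it stands higher in the run with the richer partner share: oak reads 63.1% at 2.50 min with 1.58 equivalents, birch 26.5% at 2.00 min with 0.527, though these two runs differ in both charges. Our own judgement is that partner present early counts the same way, so we expect the earlier equivalence time to give more target at each temperature, with east above north-east and south-east above west. At 30 s the slow dose has delivered a third of its partner and the quick dose its whole charge.

**The forecast.** It gave north-east > east > south-east > west at 2.5 min and east > north-east > south-east > west at 30 s, with 51% first and 42% last, against a cap of 52.7%: “Hot flasks should reach the cap.” We part from it on north-east, which we place below east.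

**The result.** The order is east > south-east > west > north-east at 2.5 min and east > south-east > north-east > west at 30 s.

    dissolved substrate + partner → target (k = 1.70 L mol⁻¹ min⁻¹, Ea = 53.0 kJ mol⁻¹)
    dissolved substrate + target → side product (k = 0.736 L mol⁻¹ min⁻¹, Ea = 45.0 kJ mol⁻¹)
    solid substrate ⇌ dissolved substrate, rate k3*(cs3 - [dissolved substrate]) while solid is left; crystals form when [dissolved substrate] > cs3 (solubility = 0.630 M, k = 5.34 min⁻¹)
    (constants at 35 °C)

**At rest.** East, at 59.4%, stands above north-east, at 41.9%, and south-east, at 53.3%, above west, at 49.3%. With 2.5 M of solid, the north-east recipe reckons to an equivalence time of 2.37 min, past the end of its feed at 1.5 min, so that dose stops short of the solid at 0.632 equiv, and this neighbour flask gives 22.8% target beside 73.8% side product. Left to 25.0 min, east stays at 59.4% and north-east at 42.0%. At 2.5 min south-east still holds 13.8% dissolved substrate and west 20.2%, and by 25.0 min south-east has climbed from 53.3% to 55.3% target and west from 49.3% to 53.6%.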